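(All runs are calculated for an exercise, and the scatter is random.)

The reagent stands at 0.800 equiv in the flask, and the bench rule for a limiting reagent takes that figure as the fraction of the solid substrate that can end as target.

| flask | solid substrate | reagent | remark | time |
|---|---|---|---|---|
| zeta | 0.050 M | 0.40 equiv | run made earlier |  |
| eta | 0.050 M | 0.60 equiv | run made earlier |  |
| flask | 0.050 M | 0.800 equiv |  | 4.0 h |

| run | time / h | target / % | solid product / % |
|---|---|---|---|
| zeta | 0.250 | 2.5 | 0 |
| zeta | 0.667 | 8.4 | 0 |
| zeta | 1.33 | 11.3 | 0 |
| zeta | 3.00 | 16.0 | 1.6 |
| eta | 0.250 | 3.1 | 0.7 |
| eta | 0.667 | 10.3 | 1.7 |
| eta | 1.33 | 19.6 | 0 |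
| eta | 3.00 | 19.0 | 0.8 |

(each reading ± 1 percentage point)

1. target and solid product together at 4.0 h, in percent of the solid substrate charged
2. concentration of dissolved substrate in solution at 4.0 h, in percent of saturation

- for target the solid product is counted in
- as a solid, counted per litre of solution: solid substrate, solid product
- what was read earlier has a scatter of 1 percentage point, one standard deviation
- at the start none of the solid substrate is in solution
- dissolved substrate means what is dissolved; the solid is not counted in it

The eta run shows where that rule stops. Its last two target readings lie 0.6 percentage points apart, inside the scatter of 1 point, so replacing the flat stretch by its mean costs little. That mean, divided by the charge of reagent, gives 0.322, the yield per equivalent: target as a fraction of the solid substrate charged, for each equivalent of reagent. The bench rule would need this ratio to be 1. The ratio is also no constant, since the zeta run reads 0.400 at its last reading. The eta run stands nearer in charge, so the reckoning here takes its ratio and gives the flask 25.8%.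

The forecast gives 27% on the ground that “the plateau scales roughly with charge”, a yield 1.3 points above the reckoning here; on separate grounds, from the lag and from undissolved solid remaining, it puts dissolved substrate at 97% of saturation.

The flask gives 23.8% of target and solid product together, with dissolved substrate at 102% of saturation.

    solid substrate ⇌ dissolved substrate, rate k1*(cs1 - [dissolved substrate]) while solid is left; crystals form when [dissolved substrate] > cs1 (solubility = 28.0 mM, k = 0.0290 /min)
    dissolved substrate + reagent ⇌ target (K = 63.0 /M, k = 0.700 /M/min)
    reagent → side product (k = 0.00680 /min)
    solid product ⇌ target, rate k4*(cs4 - [target]) while solid is left; crystals form when [target] > cs4 (solubility = 25.0 mM, k = 1.10 /min)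

That yield is no plateau, for the same flask held 27.1% at 2.00 h. Its yield per equivalent comes to 0.297, against the carried 0.322. Applied to the neighbour flask with 1.40 equiv, read at 4.00 h, the carried ratio predicts 45.1%, and that flask gives 40.2%.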